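**Retrosynthetic overview**

1. The target is a (7R,7′R,8S,8′S)-syringaresinol-type furofuran (cis-fused 3,7-dioxabicyclo[3.3.0]octane). Its two syringyl oxygens carry 8-O-4 guaiacylglycerol ethers: unit D (erythro, 7S,8R) on one side, and unit B (threo, 7R,8R) extended by unit A (erythro, 7R,8S) on the other.
2. Key disconnection: the aryl–C-7′ bond together with the C-8′–C-9′ bond. A monocyclic 3-substituted 2,3-dihydrofuran with a methoxymethyl ether on the C-7 oxygen (34) and the aryltrifluoroborate of the unit-D half (43) are joined in one Lewis-acid cascade: Prins-type ring closure, then aryl transfer to the bicyclic oxocarbenium ion.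
3. Enabling feature: C-7′ is acetal-like. It is bonded to the ring oxygen of the second tetrahydrofuran ring, to bridgehead C-8′ and to the aryl ipso carbon, so it can be an oxocarbenium carbon. C-8′ is then the β-carbon of an enol ether, and the cis-fused bicycle offers only its convex face, which places the incoming aryl group exo.
4. Ring order: the dihydrofuran (future aryl-bearing ring: O, C-9, C-8, C-8′, C-7′) is made first by dehydration of an aldol-derived lactol. The ring bearing the left syringyl group (C-7, O, C-9′, C-8′, C-8) closes in the key step. C-7 and C-8 come from an Evans syn-aldol of a pent-4-enoyl imide.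
5. All six side-chain stereocentres come from Evans syn-aldols of aryloxyacetyl imides (threo); the erythro units follow by Mitsunobu inversion at C-7. The chain A→B→core grows by repeating phenol alkylation, aldol, and cleavage of a propenyl group to the next aldehyde.

Key step: step 26

Assumption: lignan numbering is used (C-7 benzylic, C-8, C-9 in each C6–C3 unit; primed numbers for the furofuran half that receives the new aryl group), and the propenylphenols 3 and 13 are taken as (E)-isomers, whose geometry is irrelevant because the double bond is cleaved later.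

**Route**

Step 1
Reactants: 1 vanillin
Product: 2 4-formyl-2-methoxyphenyl pivalate
Conditions: PivCl, Et3N, DMAP (cat.), CH2Cl2, 0 °C → rt
Reagents that add atoms: pivaloyl chloride CC(C)(C)C(Cl)=O
Why: O-acylation of the phenol (DMAP catalysis) should give the pivalate, chosen because it is inert to borohydride and boron enolates and because an electron-poor aryl ester later suppresses ionisation at benzylic C-7.

Step 2
Reactants: 3 (E)-isoeugenol; 4 (R)-4-benzyl-3-(chloroacetyl)oxazolidin-2-one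
Product: 5 (R)-4-benzyl-3-{[2-methoxy-4-((E)-prop-1-enyl)phenoxy]acetyl}oxazolidin-2-one
Conditions: K2CO3, NaI (cat.), acetone, 45 °C
Reagents that add atoms: none
Why: Williamson etherification, in which the phenoxide displaces the α-halide of the imide by SN2 (iodide catalysis), should be much faster than attack at the imide carbonyl.

Step 3
Reactants: 5 aryloxyacetyl imide; 2 4-formyl-2-methoxyphenyl pivalate
Product: 7 syn-aldol adduct (2R,3S) carrying the (R)-auxiliary, via boron enolate 6 (not isolated)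
Conditions: Bu2BOTf, i-Pr2NEt, CH2Cl2, 0 °C; then 2, −78 → 0 °C; MeOH/pH 7 buffer
Reagents that add atoms: none
Why: Evans syn-aldol reaction, in which the Z-boron enolate reacts through a Zimmerman–Traxler chair on the face opposite the benzyl group of the (R)-auxiliary, should give the (2R,3S) adduct, i.e. the threo (7S,8S) arrangement of hydroxyl and aryloxy groups.

Step 4
Reactants: 7 syn-aldol adduct
Product: 8 threo diol (1S,2S)-1-(3-methoxy-4-pivaloyloxyphenyl)-2-[2-methoxy-4-(prop-1-enyl)phenoxy]propane-1,3-diol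
Conditions: NaBH4, THF/H2O (3:1), 0 °C → rt
Reagents that add atoms: none
Why: borohydride reductive cleavage of the N-acyloxazolidinone (the imide carbonyl is far more electrophilic than the hindered aryl pivalate) should release the 1,3-diol without touching a stereocentre.

Step 5
Reactants: 8 threo diol
Product: 9 primary TBS ether of 8 (benzylic hydroxyl free)
Conditions: TBSCl, imidazole, CH2Cl2, 0 °C
Reagents that add atoms: tert-butyldimethylsilyl chloride CC(C)(C)[Si](C)(C)Cl
Why: silylation is selective for the primary hydroxyl group on steric grounds and leaves the benzylic alcohol free for inversion.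

Step 6
Reactants: 9 threo mono-silyl ether
Product: 10 erythro (7R,8S) benzoate
Conditions: PhCO2H, PPh3, DIAD, THF, 0 °C → rt
Reagents that add atoms: benzoic acid OC(=O)c1ccccc1
Why: Mitsunobu esterification displaces the oxyphosphonium ion by SN2 with inversion at C-7 and should convert threo into erythro, the electron-poor pivaloyloxy-aryl ring disfavouring an SN1 path.

Step 7
Reactants: 10 erythro benzoate
Product: 12 unit-A aldehyde 4-{[(1R,2S)-1-benzoyloxy-3-(TBS-oxy)-1-(3-methoxy-4-pivaloyloxyphenyl)propan-2-yl]oxy}-3-methoxybenzaldehyde, via vicinal diol 11 (not isolated)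
Conditions: OsO4 (cat.), NaIO4, 2,6-lutidine, dioxane/H2O, rt
Reagents that add atoms: osmium tetroxide O=[Os](=O)(=O)=O (catalytic; its oxygen, renewed from sodium periodate [Na+].[O-]I(=O)(=O)=O and water, ends in the aldehyde)
Why: Lemieux–Johnson oxidative cleavage (osmylation of the electron-rich styrenyl double bond, periodate glycol fission) should unmask the aryl aldehyde without touching esters or silyl ether.

Step 8
Reactants: 13 (E)-2,6-dimethoxy-4-(prop-1-enyl)phenol; 14 (S)-4-benzyl-3-(chloroacetyl)oxazolidin-2-one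
Product: 15 (S)-4-benzyl-3-{[2,6-dimethoxy-4-((E)-prop-1-enyl)phenoxy]acetyl}oxazolidin-2-one
Conditions: K2CO3, NaI (cat.), acetone, 50 °C
Reagents that add atoms: none
Why: Williamson etherification as in step 2, here with the more hindered 2,6-dimethoxyphenoxide.

Step 9
Reactants: 15 aryloxyacetyl imide; 12 unit-A aldehyde
Product: 17 syn-aldol adduct (2S,3R) carrying the (S)-auxiliary, via boron enolate 16 (not isolated)
Conditions: Bu2BOTf, i-Pr2NEt, CH2Cl2, 0 °C; then 12, −78 → 0 °C; MeOH/pH 7 buffer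
Reagents that add atoms: none
Why: Evans syn-aldol reaction with the (S)-auxiliary should give, by reagent control independent of the remote stereocentres of unit A, the (2S,3R) adduct, i.e. the threo (7R,8R) configuration of unit B.

Step 10
Reactants: 17 syn-aldol adduct
Product: 18 threo (7R,8R) diol of unit B
Conditions: NaBH4, THF/H2O (3:1), 0 °C → rt
Reagents that add atoms: none
Why: borohydride reductive removal of the auxiliary as in step 4, with the secondary benzoate and the aryl pivalate expected to survive at this temperature.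

Step 11
Reactants: 18 threo diol
Product: 19 bis-TBS ether of 18
Conditions: TBSOTf, 2,6-lutidine, CH2Cl2, −20 → 0 °C
Reagents that add atoms: tert-butyldimethylsilyl triflate CC(C)(C)[Si](C)(C)OS(=O)(=O)C(F)(F)F
Why: the silyl triflate with a hindered pyridine base silylates both the primary and the hindered benzylic hydroxyl group.

Step 12
Reactants: 19 bis-TBS ether
Product: 21 trimer aldehyde (3,5-dimethoxybenzaldehyde whose 4-oxygen carries protected unit B and unit A), via vicinal diol 20 (not isolated)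
Conditions: OsO4 (cat.), NaIO4, 2,6-lutidine, dioxane/H2O, rt
Reagents that add atoms: osmium tetroxide O=[Os](=O)(=O)=O (catalytic; its oxygen, renewed from sodium periodate [Na+].[O-]I(=O)(=O)=O and water, ends in the aldehyde)
Why: Lemieux–Johnson cleavage as in step 7 should deliver the 4-alkoxy-3,5-dimethoxybenzaldehyde needed for the core aldol.

Step 13
Reactants: 22 (R)-4-benzyloxazolidin-2-one; 23 pent-4-enoyl chloride
Product: 25 (R)-4-benzyl-3-(pent-4-enoyl)oxazolidin-2-one, via lithium oxazolidinide 24 (not isolated)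
Conditions: n-BuLi, THF, −78 °C; then 23, −78 → 0 °C
Reagents that add atoms: none
Why: N-acylation of the lithiated oxazolidinone with an acid chloride is the standard preparation of an Evans imide.

Step 14
Reactants: 25 pentenoyl imide; 21 trimer aldehyde
Product: 27 syn-aldol adduct (2R,3R) carrying the (R)-auxiliary, via boron enolate 26 (not isolated)
Conditions: Bu2BOTf, i-Pr2NEt, CH2Cl2, 0 °C; then 21, −78 → 0 °C; MeOH/pH 7 buffer
Reagents that add atoms: none
Why: Evans syn-aldol reaction with the (R)-auxiliary should set C-7 (R) and C-8 of the furofuran in the syn relationship that later places the syringyl ring exo, the allyl group being the two-carbon precursor of C-8′ and C-7′.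

Step 15
Reactants: 27 syn-aldol adduct
Product: 28 methoxymethyl ether of 27
Conditions: MOMCl, i-Pr2NEt, Bu4NI (cat.), CH2Cl2, 0 °C → rt
Reagents that add atoms: chloromethyl methyl ether COCCl
Why: alkoxymethylation of the β-hydroxy imide under amine-base conditions (no retro-aldol) installs the O–CH2–OMe group whose CH2 later becomes C-9′.

Step 16
Reactants: 28 MOM ether
Product: 29 primary alcohol (2S)-2-[(R)-aryl(methoxymethoxy)methyl]pent-4-en-1-ol (aryl = the ring of 21)
Conditions: NaBH4, THF/H2O (3:1), 0 °C → rt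
Reagents that add atoms: none
Why: borohydride reductive cleavage of the imide as in step 4 frees the C-9 hydroxyl group.

Step 17
Reactants: 29 alkenol
Product: 32 lactol (4S)-4-[(R)-aryl(methoxymethoxy)methyl]tetrahydrofuran-2-ol as an anomeric mixture, via triol 30 (not isolated), via hydroxy aldehyde 31 (not isolated)
Conditions: OsO4 (cat.), NaIO4, 2,6-lutidine, dioxane/H2O, rt
Reagents that add atoms: osmium tetroxide O=[Os](=O)(=O)=O (catalytic; its oxygen, renewed from sodium periodate [Na+].[O-]I(=O)(=O)=O and water, ends in the lactol hydroxyl)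
Why: Lemieux–Johnson cleavage of the terminal alkene gives the γ-hydroxy aldehyde, which should close spontaneously to the five-membered lactol (ring O, C-9, C-8, C-8′, C-7′).

Step 18
Reactants: 32 lactol
Product: 34 (3S)-3-[(R)-aryl(methoxymethoxy)methyl]-2,3-dihydrofuran, via anomeric mesylate 33 (not isolated)
Conditions: MsCl, Et3N, THF, −40 → 60 °C; chromatography on Et3N-deactivated silica
Reagents that add atoms: none
Why: sulfonylation of the anomeric hydroxyl group and base-induced elimination (lactol dehydration) should give the cyclic enol ether, C-8′ being the only carbon that can lose a proton.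

Step 19
Reactants: 35 4-bromo-2,6-dimethoxyphenol; 14 (S)-4-benzyl-3-(chloroacetyl)oxazolidin-2-one
Product: 36 (S)-4-benzyl-3-[(4-bromo-2,6-dimethoxyphenoxy)acetyl]oxazolidin-2-one
Conditions: K2CO3, NaI (cat.), acetone, 50 °C
Reagents that add atoms: none
Why: Williamson etherification as in step 2.

Step 20
Reactants: 36 aryloxyacetyl imide; 2 4-formyl-2-methoxyphenyl pivalate
Product: 38 syn-aldol adduct (2S,3R) carrying the (S)-auxiliary, via boron enolate 37 (not isolated)
Conditions: Bu2BOTf, i-Pr2NEt, CH2Cl2, 0 °C; then 2, −78 → 0 °C; MeOH/pH 7 buffer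
Reagents that add atoms: none
Why: Evans syn-aldol reaction with the (S)-auxiliary should give the (2S,3R) adduct, i.e. the threo (7R,8R) precursor of unit D.

Step 21
Reactants: 38 syn-aldol adduct
Product: 39 threo diol (1R,2R)-2-(4-bromo-2,6-dimethoxyphenoxy)-1-(3-methoxy-4-pivaloyloxyphenyl)propane-1,3-diol
Conditions: NaBH4, THF/H2O (3:1), 0 °C → rt
Reagents that add atoms: none
Why: borohydride reductive removal of the auxiliary as in step 4.

Step 22
Reactants: 39 threo diol
Product: 40 primary TBS ether of 39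
Conditions: TBSCl, imidazole, CH2Cl2, 0 °C
Reagents that add atoms: tert-butyldimethylsilyl chloride CC(C)(C)[Si](C)(C)Cl
Why: selective silylation of the primary hydroxyl group as in step 5.

Step 23
Reactants: 40 threo mono-silyl ether
Product: 41 erythro (7S,8R) benzoate aryl bromide
Conditions: PhCO2H, PPh3, DIAD, THF, 0 °C → rt
Reagents that add atoms: benzoic acid OC(=O)c1ccccc1
Why: Mitsunobu esterification with SN2 inversion at C-7, as in step 6, should give the erythro configuration of unit D.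

Step 24
Reactants: 41 aryl bromide
Product: 42 aryl pinacol boronate
Conditions: B2pin2, Pd(dppf)Cl2 (cat.), KOAc, dioxane, 90 °C
Reagents that add atoms: bis(pinacolato)diboron CC1(C)OB(OC1(C)C)B1OC(C)(C)C(C)(C)O1
Why: Miyaura borylation of the unhindered aryl bromide tolerates the esters and the silyl ether.

Step 25
Reactants: 42 aryl pinacol boronate
Product: 43 potassium aryltrifluoroborate
Conditions: KHF2, MeOH/H2O, rt
Reagents that add atoms: potassium hydrogen difluoride [K+].[F-].F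
Why: fluoride exchange at boron converts the pinacol boronate into the trifluoroborate, the storable precursor of the aryldifluoroborane used in the key step.

Step 26
Reactants: 34 dihydrofuran MOM ether; 43 potassium aryltrifluoroborate
Product: 46 fully protected target, via aryldifluoroborane 44 (not isolated), via bicyclic oxocarbenium ion 45 (not isolated)
Conditions: BF3·OEt2, 2,6-di-tert-butyl-4-methylpyridine, CH2Cl2/MeCN, −40 → 0 °C; aq. NaHCO3
Reagents that add atoms: none
Why: Proposed new method: BF3·OEt2 converts 43 into aryldifluoroborane 44, which abstracts methoxide from the MOM acetal of 34 to give the C-7–O=CH2+ oxocarbenium ion paired with the borate ArBF2(OMe)−; the nucleophilic β-carbon (C-8′) of the 2,3-dihydrofuran attacks this carbon and generates the bicyclic oxocarbenium ion 45 (O=C-7′+), to which the borate transfers its aryl group by ipso substitution. The closest known reaction types are the Lewis-acid cyclisation of dihydrofuranyl carbinol acetals to furofuran acetals and the BF3-mediated coupling of electron-rich aryltrifluoroborates with cyclic mixed acetals. The new tetrahydrofuran ring (C-7, O, C-9′, C-8′, C-8) closes in a five-membered Prins-type mode in which the enol-ether π bond is exocyclic and the oxocarbenium C=O+ endocyclic to the forming ring. C-8′ is set by the tether, because the CH2+ carbon is delivered from the C-7 oxygen on the face of the dihydrofuran that already carries C-7, so only the cis-fused 3,7-dioxabicyclo[3.3.0]octane can form. C-7′ is set by the shape of ion 45, the aryl group being delivered to its convex face, anti to the C-8′–C-9′ bond, which should give the exo aryl group (7′R). The step needs ionisation of the O,O-acetal in preference to the benzylic silyl ethers and esters (secured by low temperature, the weak Lewis acid, the hindered base and the electron-poor pivaloyloxy-aryl rings) and ipso rather than ortho attack on the arene (secured by the C–B bond and by the crowding of the positions next to the methoxy groups).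

Step 27
Reactants: 46 fully protected target
Product: 47 tetrakis-TBS ether of the target (silyl groups on O-9 of units A, B and D and on O-7 of unit B)
Conditions: DIBAL-H (excess), CH2Cl2, −78 → −40 °C; Rochelle salt work-up
Reagents that add atoms: none
Why: hydride reduction cleaves the two benzoates and the two aryl pivalates together at low temperature, before any phenoxide meets a benzylic ester under basic conditions, so that no quinone methide can form by loss of benzoate.

Step 28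
Reactants: 47 tetrakis-TBS ether
Product: 48 CNP0316493.1 (target)
Conditions: TBAF, AcOH, THF, 0 °C → rt
Reagents that add atoms: none
Why: fluoride-mediated desilylation buffered with acetic acid removes the four silyl ethers without base- or acid-induced epimerisation of the benzylic carbinols.

**Compound list**

1 | vanillin (4-hydroxy-3-methoxybenzaldehyde) | COc1cc(C=O)ccc1O | starting material
2 | 4-formyl-2-methoxyphenyl pivalate | COc1cc(C=O)ccc1OC(=O)C(C)(C)C | intermediate
3 | (E)-isoeugenol, 2-methoxy-4-(prop-1-enyl)phenol | COc1cc(/C=C/C)ccc1O | starting material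
4 | (R)-4-benzyl-3-(chloroacetyl)oxazolidin-2-one | ClCC(=O)N1[C@H](Cc2ccccc2)COC1=O | starting material
5 | (R)-4-benzyl-3-{[2-methoxy-4-((E)-prop-1-enyl)phenoxy]acetyl}oxazolidin-2-one | COc1cc(/C=C/C)ccc1OCC(=O)N1[C@H](Cc2ccccc2)COC1=O | intermediate
6 | (Z)-O-dibutylboryl enolate of 5 | COc1cc(/C=C/C)ccc1O/C=C(\OB(CCCC)CCCC)N1[C@H](Cc2ccccc2)COC1=O | intermediate
7 | (R)-4-benzyl-3-[(2R,3S)-3-hydroxy-3-(3-methoxy-4-pivaloyloxyphenyl)-2-(2-methoxy-4-propenylphenoxy)propanoyl]oxazolidin-2-one | COc1cc([C@H](O)[C@H](C(=O)N2[C@H](Cc3ccccc3)COC2=O)Oc2ccc(/C=C/C)cc2OC)ccc1OC(=O)C(C)(C)C | intermediate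
8 | threo diol, (1S,2S)-1-(3-methoxy-4-pivaloyloxyphenyl)-2-(2-methoxy-4-propenylphenoxy)propane-1,3-diol | COc1cc([C@H](O)[C@H](CO)Oc2ccc(/C=C/C)cc2OC)ccc1OC(=O)C(C)(C)C | intermediate
9 | 3-O-TBS ether of 8 (1S,2S; benzylic OH free) | COc1cc([C@H](O)[C@H](CO[Si](C)(C)C(C)(C)C)Oc2ccc(/C=C/C)cc2OC)ccc1OC(=O)C(C)(C)C | intermediate
10 | erythro benzoate, (1R,2S)-1-benzoyloxy-3-(TBS-oxy)-1-(3-methoxy-4-pivaloyloxyphenyl)-2-(2-methoxy-4-propenylphenoxy)propane | COc1cc([C@@H](OC(=O)c2ccccc2)[C@H](CO[Si](C)(C)C(C)(C)C)Oc2ccc(/C=C/C)cc2OC)ccc1OC(=O)C(C)(C)C | intermediate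
11 | vicinal diol from the propenyl group of 10 (new carbinol centres undefined) | COc1cc([C@@H](OC(=O)c2ccccc2)[C@H](CO[Si](C)(C)C(C)(C)C)Oc2ccc(C(O)C(C)O)cc2OC)ccc1OC(=O)C(C)(C)C | intermediate
12 | unit-A aldehyde, 4-{[(1R,2S)-1-benzoyloxy-3-(TBS-oxy)-1-(3-methoxy-4-pivaloyloxyphenyl)propan-2-yl]oxy}-3-methoxybenzaldehyde | COc1cc([C@@H](OC(=O)c2ccccc2)[C@H](CO[Si](C)(C)C(C)(C)C)Oc2ccc(C=O)cc2OC)ccc1OC(=O)C(C)(C)C | intermediate
13 | (E)-2,6-dimethoxy-4-(prop-1-enyl)phenol | COc1cc(/C=C/C)cc(OC)c1O | starting material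
14 | (S)-4-benzyl-3-(chloroacetyl)oxazolidin-2-one | ClCC(=O)N1[C@@H](Cc2ccccc2)COC1=O | starting material
15 | (S)-4-benzyl-3-{[2,6-dimethoxy-4-((E)-prop-1-enyl)phenoxy]acetyl}oxazolidin-2-one | COc1cc(/C=C/C)cc(OC)c1OCC(=O)N1[C@@H](Cc2ccccc2)COC1=O | intermediate
16 | (Z)-O-dibutylboryl enolate of 15 | COc1cc(/C=C/C)cc(OC)c1O/C=C(\OB(CCCC)CCCC)N1[C@@H](Cc2ccccc2)COC1=O | intermediate
17 | (2S,3R) syn-aldol adduct of 15 with 12, (S)-auxiliary attached | COc1cc([C@@H](OC(=O)c2ccccc2)[C@H](CO[Si](C)(C)C(C)(C)C)Oc2ccc([C@@H](O)[C@@H](C(=O)N3[C@@H](Cc4ccccc4)COC3=O)Oc3c(OC)cc(/C=C/C)cc3OC)cc2OC)ccc1OC(=O)C(C)(C)C | intermediate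
18 | threo (7R,8R) diol of unit B carrying protected unit A and the propenyl-syringyl ether | COc1cc([C@@H](OC(=O)c2ccccc2)[C@H](CO[Si](C)(C)C(C)(C)C)Oc2ccc([C@@H](O)[C@@H](CO)Oc3c(OC)cc(/C=C/C)cc3OC)cc2OC)ccc1OC(=O)C(C)(C)C | intermediate
19 | bis-TBS ether of 18 | COc1cc([C@@H](OC(=O)c2ccccc2)[C@H](CO[Si](C)(C)C(C)(C)C)Oc2ccc([C@@H](O[Si](C)(C)C(C)(C)C)[C@@H](CO[Si](C)(C)C(C)(C)C)Oc3c(OC)cc(/C=C/C)cc3OC)cc2OC)ccc1OC(=O)C(C)(C)C | intermediate
20 | vicinal diol from the propenyl group of 19 (new carbinol centres undefined) | COc1cc([C@@H](OC(=O)c2ccccc2)[C@H](CO[Si](C)(C)C(C)(C)C)Oc2ccc([C@@H](O[Si](C)(C)C(C)(C)C)[C@@H](CO[Si](C)(C)C(C)(C)C)Oc3c(OC)cc(C(O)C(C)O)cc3OC)cc2OC)ccc1OC(=O)C(C)(C)C | intermediate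
21 | trimer aldehyde, 3,5-dimethoxybenzaldehyde whose 4-oxygen is bonded to C-8 of bis-TBS unit B (7R,8R), itself bearing unit A (7R,8S; 7-O-benzoyl, 9-O-TBS, 4-O-pivaloyl) | COc1cc([C@@H](OC(=O)c2ccccc2)[C@H](CO[Si](C)(C)C(C)(C)C)Oc2ccc([C@@H](O[Si](C)(C)C(C)(C)C)[C@@H](CO[Si](C)(C)C(C)(C)C)Oc3c(OC)cc(C=O)cc3OC)cc2OC)ccc1OC(=O)C(C)(C)C | intermediate
22 | (R)-4-benzyloxazolidin-2-one | O=C1N[C@H](Cc2ccccc2)CO1 | starting material
23 | pent-4-enoyl chloride | C=CCCC(Cl)=O | starting material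
24 | lithium salt of 22 | [Li+].O=C1[N-][C@H](Cc2ccccc2)CO1 | intermediate
25 | (R)-4-benzyl-3-(pent-4-enoyl)oxazolidin-2-one | C=CCCC(=O)N1[C@H](Cc2ccccc2)COC1=O | intermediate
26 | (Z)-O-dibutylboryl enolate of 25 | C=CC/C=C(\OB(CCCC)CCCC)N1[C@H](Cc2ccccc2)COC1=O | intermediate
27 | (R)-4-benzyl-3-{(2R)-2-[(R)-aryl(hydroxy)methyl]pent-4-enoyl}oxazolidin-2-one, aryl = ring of 21 | COc1cc([C@@H](OC(=O)c2ccccc2)[C@H](CO[Si](C)(C)C(C)(C)C)Oc2ccc([C@@H](O[Si](C)(C)C(C)(C)C)[C@@H](CO[Si](C)(C)C(C)(C)C)Oc3c(OC)cc([C@H](O)[C@@H](CC=C)C(=O)N4[C@H](Cc5ccccc5)COC4=O)cc3OC)cc2OC)ccc1OC(=O)C(C)(C)C | intermediate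
28 | methoxymethyl ether of 27 | COc1cc([C@@H](OC(=O)c2ccccc2)[C@H](CO[Si](C)(C)C(C)(C)C)Oc2ccc([C@@H](O[Si](C)(C)C(C)(C)C)[C@@H](CO[Si](C)(C)C(C)(C)C)Oc3c(OC)cc([C@H](OCOC)[C@@H](CC=C)C(=O)N4[C@H](Cc5ccccc5)COC4=O)cc3OC)cc2OC)ccc1OC(=O)C(C)(C)C | intermediate
29 | (2S)-2-[(R)-aryl(methoxymethoxy)methyl]pent-4-en-1-ol | COc1cc([C@@H](OC(=O)c2ccccc2)[C@H](CO[Si](C)(C)C(C)(C)C)Oc2ccc([C@@H](O[Si](C)(C)C(C)(C)C)[C@@H](CO[Si](C)(C)C(C)(C)C)Oc3c(OC)cc([C@H](OCOC)[C@@H](CC=C)CO)cc3OC)cc2OC)ccc1OC(=O)C(C)(C)C | intermediate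
30 | triol from dihydroxylation of the alkene of 29 (new carbinol centre undefined) | COc1cc([C@@H](OC(=O)c2ccccc2)[C@H](CO[Si](C)(C)C(C)(C)C)Oc2ccc([C@@H](O[Si](C)(C)C(C)(C)C)[C@@H](CO[Si](C)(C)C(C)(C)C)Oc3c(OC)cc([C@H](OCOC)[C@@H](CC(O)CO)CO)cc3OC)cc2OC)ccc1OC(=O)C(C)(C)C | intermediate
31 | γ-hydroxy aldehyde, (3S)-3-(hydroxymethyl)-4-aryl-4-(methoxymethoxy)butanal | COc1cc([C@@H](OC(=O)c2ccccc2)[C@H](CO[Si](C)(C)C(C)(C)C)Oc2ccc([C@@H](O[Si](C)(C)C(C)(C)C)[C@@H](CO[Si](C)(C)C(C)(C)C)Oc3c(OC)cc([C@H](OCOC)[C@@H](CC=O)CO)cc3OC)cc2OC)ccc1OC(=O)C(C)(C)C | intermediate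
32 | lactol, (4S)-4-[(R)-aryl(methoxymethoxy)methyl]tetrahydrofuran-2-ol (anomeric mixture) | COc1cc([C@@H](OC(=O)c2ccccc2)[C@H](CO[Si](C)(C)C(C)(C)C)Oc2ccc([C@@H](O[Si](C)(C)C(C)(C)C)[C@@H](CO[Si](C)(C)C(C)(C)C)Oc3c(OC)cc([C@H](OCOC)[C@@H]4COC(O)C4)cc3OC)cc2OC)ccc1OC(=O)C(C)(C)C | intermediate
33 | anomeric mesylate of 32 | COc1cc([C@@H](OC(=O)c2ccccc2)[C@H](CO[Si](C)(C)C(C)(C)C)Oc2ccc([C@@H](O[Si](C)(C)C(C)(C)C)[C@@H](CO[Si](C)(C)C(C)(C)C)Oc3c(OC)cc([C@H](OCOC)[C@@H]4COC(OS(C)(=O)=O)C4)cc3OC)cc2OC)ccc1OC(=O)C(C)(C)C | intermediate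
34 | (3S)-3-[(R)-aryl(methoxymethoxy)methyl]-2,3-dihydrofuran | COc1cc([C@@H](OC(=O)c2ccccc2)[C@H](CO[Si](C)(C)C(C)(C)C)Oc2ccc([C@@H](O[Si](C)(C)C(C)(C)C)[C@@H](CO[Si](C)(C)C(C)(C)C)Oc3c(OC)cc([C@H](OCOC)[C@@H]4COC=C4)cc3OC)cc2OC)ccc1OC(=O)C(C)(C)C | intermediate
35 | 4-bromo-2,6-dimethoxyphenol | COc1cc(Br)cc(OC)c1O | starting material
36 | (S)-4-benzyl-3-[(4-bromo-2,6-dimethoxyphenoxy)acetyl]oxazolidin-2-one | COc1cc(Br)cc(OC)c1OCC(=O)N1[C@@H](Cc2ccccc2)COC1=O | intermediate
37 | (Z)-O-dibutylboryl enolate of 36 | COc1cc(Br)cc(OC)c1O/C=C(\OB(CCCC)CCCC)N1[C@@H](Cc2ccccc2)COC1=O | intermediate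
38 | (S)-4-benzyl-3-[(2S,3R)-2-(4-bromo-2,6-dimethoxyphenoxy)-3-hydroxy-3-(3-methoxy-4-pivaloyloxyphenyl)propanoyl]oxazolidin-2-one | Brc1cc(OC)c(O[C@H](C(=O)N2[C@@H](Cc3ccccc3)COC2=O)[C@H](O)c2ccc(OC(=O)C(C)(C)C)c(OC)c2)c(OC)c1 | intermediate
39 | threo diol, (1R,2R)-2-(4-bromo-2,6-dimethoxyphenoxy)-1-(3-methoxy-4-pivaloyloxyphenyl)propane-1,3-diol | Brc1cc(OC)c(O[C@H](CO)[C@H](O)c2ccc(OC(=O)C(C)(C)C)c(OC)c2)c(OC)c1 | intermediate
40 | 3-O-TBS ether of 39 (1R,2R; benzylic OH free) | Brc1cc(OC)c(O[C@H](CO[Si](C)(C)C(C)(C)C)[C@H](O)c2ccc(OC(=O)C(C)(C)C)c(OC)c2)c(OC)c1 | intermediate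
41 | erythro benzoate, (1S,2R)-1-benzoyloxy-2-(4-bromo-2,6-dimethoxyphenoxy)-3-(TBS-oxy)-1-(3-methoxy-4-pivaloyloxyphenyl)propane | Brc1cc(OC)c(O[C@H](CO[Si](C)(C)C(C)(C)C)[C@@H](OC(=O)c2ccccc2)c2ccc(OC(=O)C(C)(C)C)c(OC)c2)c(OC)c1 | intermediate
42 | pinacol boronate corresponding to 41 (Bpin in place of Br) | CC1(C)OB(OC1(C)C)c1cc(OC)c(O[C@H](CO[Si](C)(C)C(C)(C)C)[C@@H](OC(=O)c2ccccc2)c2ccc(OC(=O)C(C)(C)C)c(OC)c2)c(OC)c1 | intermediate
43 | potassium trifluoroborate corresponding to 41 | [K+].F[B-](F)(F)c1cc(OC)c(O[C@H](CO[Si](C)(C)C(C)(C)C)[C@@H](OC(=O)c2ccccc2)c2ccc(OC(=O)C(C)(C)C)c(OC)c2)c(OC)c1 | intermediate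
44 | aryldifluoroborane from 43 | FB(F)c1cc(OC)c(O[C@H](CO[Si](C)(C)C(C)(C)C)[C@@H](OC(=O)c2ccccc2)c2ccc(OC(=O)C(C)(C)C)c(OC)c2)c(OC)c1 | intermediate
45 | cis-fused bicyclic oxocarbenium ion (6-aryl-3,7-dioxabicyclo[3.3.0]oct-2-en-3-ium; O=C-7′+) | COc1cc([C@@H](OC(=O)c2ccccc2)[C@H](CO[Si](C)(C)C(C)(C)C)Oc2ccc([C@@H](O[Si](C)(C)C(C)(C)C)[C@@H](CO[Si](C)(C)C(C)(C)C)Oc3c(OC)cc([C@@H]4OC[C@@H]5[C@H]4C[O+]=C5)cc3OC)cc2OC)ccc1OC(=O)C(C)(C)C | intermediate
46 | fully protected target (7R,7′R,8S,8′S furofuran; four TBS ethers, two benzoates, two aryl pivalates) | COc1cc([C@@H](OC(=O)c2ccccc2)[C@H](CO[Si](C)(C)C(C)(C)C)Oc2ccc([C@@H](O[Si](C)(C)C(C)(C)C)[C@@H](CO[Si](C)(C)C(C)(C)C)Oc3c(OC)cc([C@@H]4OC[C@@H]5[C@H]4CO[C@H]5c4cc(OC)c(O[C@H](CO[Si](C)(C)C(C)(C)C)[C@@H](OC(=O)c5ccccc5)c5ccc(OC(=O)C(C)(C)C)c(OC)c5)c(OC)c4)cc3OC)cc2OC)ccc1OC(=O)C(C)(C)C | intermediate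
47 | tetrakis-TBS ether of the target (free phenols and free C-7 hydroxyls of units A and D) | COc1cc([C@@H](O)[C@H](CO[Si](C)(C)C(C)(C)C)Oc2ccc([C@@H](O[Si](C)(C)C(C)(C)C)[C@@H](CO[Si](C)(C)C(C)(C)C)Oc3c(OC)cc([C@@H]4OC[C@@H]5[C@H]4CO[C@H]5c4cc(OC)c(O[C@H](CO[Si](C)(C)C(C)(C)C)[C@@H](O)c5ccc(O)c(OC)c5)c(OC)c4)cc3OC)cc2OC)ccc1O | intermediate
48 | CNP0316493.1 | COc1cc([C@@H](O)[C@H](CO)Oc2ccc([C@@H](O)[C@@H](CO)Oc3c(OC)cc([C@@H]4OC[C@@H]5[C@H]4CO[C@H]5c4cc(OC)c(O[C@H](CO)[C@@H](O)c5ccc(O)c(OC)c5)c(OC)c4)cc3OC)cc2OC)ccc1O | target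

**Summary and risks**

Total step count: 28. Longest linear sequence: 18 steps (steps 2–7, 9–12, 14–18, 26–28).

Steps most likely to fail:

Step 26 (Proposed new method). The borate of the only moderately electron-rich 4-alkoxy-3,5-dimethoxyphenyl group may transfer its aryl group too slowly, so that the bicyclic oxocarbenium ion is drained by proton loss, methoxide recapture or oligomerisation. The first oxocarbenium ion may also be arylated before it cyclises, or the benzylic silyl ether of unit B may ionise. The fallback separates ring closure from arylation and uses known reaction types only; it sets out from 34 and 41 and returns at 46. Compound 34 is cyclised alone with catalytic TMSOTf and 2,6-di-tert-butyl-4-methylpyridine (CH2Cl2, −78 °C; cyclisation of the enol ether onto the tethered oxocarbenium ion, with return of methoxide) to the bicyclic methyl acetal F1. Benzenesulfinic acid and CaCl2 (CH2Cl2, rt) should exchange the methoxy group to give the anomeric phenyl sulfone F2. In parallel, the aryl bromide 41 is converted by magnesium insertion in the presence of LiCl and ZnCl2 (THF, rt) into the ester-tolerant arylzinc chloride F3. F3 displaces the sulfinate of F2 (THF, rt) through the same ion 45, again on the convex face, which should give 46.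

Step 6 (the same process operates in step 23). SN2 displacement at the hindered benzylic carbon may be outrun by elimination to the α-aryloxystyrene or by partial ionisation, which would erode the inversion. The fallback replaces substitution by a redox inversion; it sets out from 9 and returns at 10. Buffered Dess–Martin oxidation (NaHCO3, CH2Cl2) gives the α-aryloxy ketone F4. Reduction with Zn(BH4)2 (Et2O, −30 °C), chelated between the ketone and the α-aryloxy oxygens and attacking opposite to the CH2OTBS group, is expected to favour the erythro alcohol F5. Benzoylation (BzCl, pyridine, DMAP) then gives 10.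

Step 18. The anomeric sulfonate may be captured by chloride or by a second lactol molecule instead of eliminating, and the acid-labile enol ether may be lost on isolation. The fallback uses a neutral syn-elimination; it sets out from 32 and returns at 34. N-(Phenylseleno)phthalimide and Bu3P (CH2Cl2, −20 °C) convert the lactol into the anomeric phenyl selenide F6. Oxidation (NaIO4, NaHCO3, THF/MeOH/H2O, 0 °C → rt) gives the selenoxide F7, whose spontaneous syn-elimination in the presence of i-Pr2NH should give 34.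

Further compounds

F1 | step 26 | bicyclic methyl acetal, 6-aryl-2-methoxy-3,7-dioxabicyclo[3.3.0]octane (aryl = ring of 21; anomeric centre undefined) | COc1cc([C@@H](OC(=O)c2ccccc2)[C@H](CO[Si](C)(C)C(C)(C)C)Oc2ccc([C@@H](O[Si](C)(C)C(C)(C)C)[C@@H](CO[Si](C)(C)C(C)(C)C)Oc3c(OC)cc([C@@H]4OC[C@@H]5[C@H]4COC5OC)cc3OC)cc2OC)ccc1OC(=O)C(C)(C)C
F2 | step 26 | anomeric phenyl sulfone, 6-aryl-2-(phenylsulfonyl)-3,7-dioxabicyclo[3.3.0]octane (anomeric centre undefined) | COc1cc([C@@H](OC(=O)c2ccccc2)[C@H](CO[Si](C)(C)C(C)(C)C)Oc2ccc([C@@H](O[Si](C)(C)C(C)(C)C)[C@@H](CO[Si](C)(C)C(C)(C)C)Oc3c(OC)cc([C@@H]4OC[C@@H]5[C@H]4COC5S(=O)(=O)c4ccccc4)cc3OC)cc2OC)ccc1OC(=O)C(C)(C)C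
F3 | step 26 | arylzinc chloride from 41 | Cl[Zn]c1cc(OC)c(O[C@H](CO[Si](C)(C)C(C)(C)C)[C@@H](OC(=O)c2ccccc2)c2ccc(OC(=O)C(C)(C)C)c(OC)c2)c(OC)c1
F4 | step 6 | α-aryloxy ketone, (2S)-3-(TBS-oxy)-1-(3-methoxy-4-pivaloyloxyphenyl)-2-(2-methoxy-4-propenylphenoxy)propan-1-one | COc1cc(C(=O)[C@H](CO[Si](C)(C)C(C)(C)C)Oc2ccc(/C=C/C)cc2OC)ccc1OC(=O)C(C)(C)C
F5 | step 6 | erythro alcohol, (1R,2S)-3-(TBS-oxy)-1-(3-methoxy-4-pivaloyloxyphenyl)-2-(2-methoxy-4-propenylphenoxy)propan-1-ol | COc1cc([C@@H](O)[C@H](CO[Si](C)(C)C(C)(C)C)Oc2ccc(/C=C/C)cc2OC)ccc1OC(=O)C(C)(C)C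
F6 | step 18 | anomeric phenyl selenide of 32 (anomeric centre undefined) | COc1cc([C@@H](OC(=O)c2ccccc2)[C@H](CO[Si](C)(C)C(C)(C)C)Oc2ccc([C@@H](O[Si](C)(C)C(C)(C)C)[C@@H](CO[Si](C)(C)C(C)(C)C)Oc3c(OC)cc([C@H](OCOC)[C@@H]4COC([Se]c5ccccc5)C4)cc3OC)cc2OC)ccc1OC(=O)C(C)(C)C
F7 | step 18 | selenoxide of F6 | COc1cc([C@@H](OC(=O)c2ccccc2)[C@H](CO[Si](C)(C)C(C)(C)C)Oc2ccc([C@@H](O[Si](C)(C)C(C)(C)C)[C@@H](CO[Si](C)(C)C(C)(C)C)Oc3c(OC)cc([C@H](OCOC)[C@@H]4COC([Se](=O)c5ccccc5)C4)cc3OC)cc2OC)ccc1OC(=O)C(C)(C)C
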